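Per minute was the unit I wanted for the teal run, which is the asked flask itself, followed so far.

the same everywhere: free monomer 10 mM; initiator 100 µM

|  | remark | time |
|---|---|---|
| teal | the very flask that is asked about, followed so far |  |
| flask |  | 30 min |

- teal (time / min: monomer in chains / %, free monomer / %): 0.667: 2, 96; 2.00: 0, 98; 3.00: 7, 92; 5.00: 16, 84; 6.00: 24, 76; 10.0: 44, 51

(scatter of a reading: 2 percentage points)

- the average divides the monomer in chains by the number of chains begun, living and dead together
- the analysis behind the earlier runs scatters by 2 percentage points, standard deviation
- the earlier runs do not show the number of chains; that part of a forecast is a guess

- average number of monomer units in a chain (chains begun, living or dead) at 30 min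
- part of the free monomer that has reacted at 30 min

I replaced the curved decay of free monomer by its mean over the last stretch of the teal run: the window constant 0.0997 /min, the logarithm of the ratio of [free monomer] at the two ends of a window divided by its length, a pseudo-first-order constant. A second way used a different reading: a parabola, the logarithm of charge over free monomer growing with the square of time, drawn through the teal reading at 5.00 min. Its slope at mid-window was 0.112 /min, and with 2 percentage points on each reading the two ways agreed there within the scatter.

They parted at 30 min. Carried on from 10.0 min, the window constant left 6.94% free monomer, and the parabola left 0.188%. I judged that the parabola cheated, because it needs chains to keep starting at a steady pace, while free monomer, from which I supposed they start, stood at half of its charge in the teal reading at 10.0 min. So I committed to 93.1% reacted. The runs show no chain count; if every initiator began a chain, the average would be 93.1, and I took that as the low end.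

The forecast gave 94%, a little above my figure, and 180, the second called “largely a guess”.

The flask gave 94.4% and 122.

    free monomer + initiator → living end + monomer in chains (k = 0.185 /M/s)
    free monomer + living end → monomer in chains + living end, rate k2*[living end]*[free monomer] (k = 26.9 /M/s)
    monomer in chains → over-reaction product (k = 2.59 × 10⁻⁵ /s)

The forecast's conversion held, and its chain length stood 1.48 times too high. My window constant had left 6.94% free monomer, and the flask held 5.6%, a gap of 1.4 points. I ran the same reckoning backwards on the same flask read at 8.0 min: 0.0997 /min from the teal reading at 10.0 min gave 62.3% free monomer, and that flask held 65.8%.

Readings and results stem from a simulated flask with made-up constants; noise was put on by code.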